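**Retrosynthetic overview**
1. Feature: in the ten-membered carbocycle C1–C10, C10 (CH–CH3) is the only stereocentre without a heteroatom and sits between C9H2 and the C1 carbinol. C9–C10 is therefore closed as an alkene by ring-closing metathesis (C8 vinyl + C1 isopropenyl), and C10 is set last by hydrogenation directed by the C1 hydroxyl.
2. Butenolide ring (O–C12(=O)–C11=C7–C6): intramolecular Horner–Wadsworth–Emmons reaction of a C6 phosphonoacetate, which carries C13, onto a C7 ketone.
3. C7–C8: catalytic asymmetric γ-silyloxyallylboration of a C7 aldehyde (sets C8, brings in the vinyl group). C6–C7: dithiane (formyl anion) addition to the epoxy aldehyde from nerol (Sharpless epoxidation sets C4 and C5, Felkin–Anh addition sets C6).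
4. C1–C10: ozonolysis of the nerol terminus, isopropenyl Grignard addition, oxidation; C1 is carried as a ketone and reduced (CBS) just before ring closure, so it needs no protecting group.
5. Ring order: epoxide (step 1), butenolide (step 14), ten-membered carbocycle (step 20).

Key step: step 20

Remark on numbering: C1 carbinol, C2, C3, C4 (epoxide C–CH3), C5 (epoxide CH), C6 (lactone O–CH), C7 (butenolide β-carbon), C8 (O-tiglate), C9, C10 (CH–CH3), C11 (butenolide α-carbon), C12 (lactone C=O), C13 (CH2OAc). Locants follow this numbering; descriptors are the CIP descriptors of each compound as it stands.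
Assumption: ring closure is taken to give the less strained ring-cis (9Z) alkene, and compounds 9, 14, 19 and 25 are taken as purchased.

Step 1
Reactants: 1 nerol
Product: 2 (2S,3R)-2,3-epoxynerol
Conditions: Ti(OiPr)4 (10 mol%), L-(+)-diethyl tartrate (12 mol%), tert-butyl hydroperoxide (anhydrous), 4 Å molecular sieves, CH2Cl2, −20 °C
Reagents that add atoms: tert-butyl hydroperoxide, CC(C)(C)OO
Why: Sharpless asymmetric epoxidation of the primary allylic alcohol, in which the titanium L-(+)-tartrate complex delivers oxygen to one face of the Z 2,3-alkene and ignores the isolated 6,7-alkene, should set C4 (R) and C5 (S) of the target.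

Step 2
Reactants: 2 (2S,3R)-2,3-epoxynerol
Product: 3 (2R,3R)-epoxy aldehyde
Conditions: TEMPO (10 mol%), PhI(OAc)2, CH2Cl2, rt
Reagents that add atoms: none
Why: Oxoammonium (TEMPO) oxidation of the primary alcohol stops at the aldehyde under near-neutral conditions that leave the epoxide and the trisubstituted alkene alone, and the α-carbon is an epoxide carbon that does not enolise.

Step 3
Reactants: 3 (2R,3R)-epoxy aldehyde; 4 1,3-dithiane
Product: 7 C6 triethylsilyl ether of the dithianyl carbinol, via 2-lithio-1,3-dithiane 5 (not isolated), via lithium alkoxide 6 (not isolated)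
Conditions: 4, n-BuLi, THF, −30 °C; then 3, −78 °C; then Et3SiCl, −78 → 0 °C
Reagents that add atoms: chlorotriethylsilane, CC[Si](Cl)(CC)CC
Why: Corey–Seebach addition of the dithiane anion as a formyl anion equivalent should follow the Felkin–Anh polar model, with attack anti to the epoxide C–O bond, to give the 5,6-anti carbinol, whose lithium alkoxide is silylated in the same flask.

Step 4
Reactants: 7 C6 triethylsilyl ether of the dithianyl carbinol
Product: 8 α-silyloxy aldehyde (C7 aldehyde)
Conditions: MeI, CaCO3, MeCN/H2O (9:1), 45 °C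
Reagents that add atoms: water, O
Why: Alkylative hydrolysis of the dithioacetal (S-methylation, then attack of water) under carbonate buffering should unmask the C7 aldehyde without acid, so the epoxide, the silyl ether and the alkene survive and C6 is not epimerised.

Step 5
Reactants: 9 (E)-3-(tert-butyldimethylsilyloxy)prop-1-enylboronic acid pinacol ester
Product: 10 (E)-3-(tert-butyldimethylsilyloxy)allylboronic acid pinacol ester
Conditions: [Ir(cod)(PPh2Me)2]PF6 (3 mol%, activated with H2), ethyl acetate, rt
Reagents that add atoms: none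
Why: Iridium hydride-catalysed alkene isomerisation (1,3-hydrogen shift) moves the double bond from conjugation with boron into conjugation with oxygen and should give the E γ-silyloxyallylboronate, a known reagent type.

Step 6
Reactants: 8 α-silyloxy aldehyde (C7 aldehyde); 10 (E)-3-(tert-butyldimethylsilyloxy)allylboronic acid pinacol ester
Product: 11 7,8-anti homoallylic alcohol with C8 OTBS
Conditions: 10 (1.5 equiv), (S)-TRIP [(S)-3,3′-bis(2,4,6-triisopropylphenyl)-1,1′-binaphthyl-2,2′-diyl hydrogen phosphate] (10 mol%), 4 Å molecular sieves, toluene, −30 °C; aqueous NaHCO3 work-up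
Reagents that add atoms: none
Why: Chiral phosphoric acid-catalysed allylboration through a closed chair transition state, in which the E geometry of 10 fixes the 7,8-anti relationship and the (S)-catalyst, assumed from simple aldehydes to direct the boronate to the si face, should set C8 as S, with the allylic oxygen arriving as its TBS ether and C7 to be oxidised away in step 9.

Step 7
Reactants: 11 7,8-anti homoallylic alcohol with C8 OTBS
Product: 13 C1 aldehyde, via ozonide 12 (not isolated)
Conditions: O3 (1.0 equiv, Sudan Red 7B as end-point indicator), CH2Cl2, −78 °C; then PPh3, −78 °C → rt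
Reagents that add atoms: ozone, [O-][O+]=O
Why: Ozonolysis with reductive work-up, stopped at one equivalent, should cleave the electron-rich trisubstituted alkene well before the monosubstituted vinyl group, which is deactivated by its allylic silyloxy substituent.

Step 8
Reactants: 13 C1 aldehyde; 14 isopropenylmagnesium bromide
Product: 15 C1,C7-diol (both C1 epimers)
Conditions: 14 (3 equiv), THF, −78 °C; H2O quench
Reagents that add atoms: none
Why: Grignard 1,2-addition to the aldehyde, after one equivalent has deprotonated the C7 hydroxyl, gives the C1 carbinol as an epimer mixture, which does not matter because C1 is oxidised in the next step.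

Step 9
Reactants: 15 C1,C7-diol (both C1 epimers)
Product: 16 C1,C7-diketone
Conditions: Dess–Martin periodinane (3 equiv), pyridine, CH2Cl2, 0 °C → rt
Reagents that add atoms: none
Why: Dess–Martin oxidation of both secondary alcohols under pyridine buffering gives the C1 isopropenyl ketone and the C7 ketone without a base strong enough to epimerise C6 or C8 or to move the vinyl group into conjugation.

Step 10
Reactants: 16 C1,C7-diketone
Product: 17 C6 alcohol (α-hydroxy ketone)
Conditions: HF·pyridine, pyridine, THF, 0 °C
Reagents that add atoms: none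
Why: Fluoride-mediated desilylation removes the triethylsilyl ether far faster than the bulkier tert-butyldimethylsilyl ether and frees the C6 hydroxyl under buffered conditions that the epoxide should tolerate.

Step 11
Reactants: 18 4-methoxybenzyl alcohol; 19 methyl 2-(dimethoxyphosphoryl)acrylate
Product: 20 methyl 2-(dimethoxyphosphoryl)-3-[(4-methoxybenzyl)oxy]propanoate
Conditions: DBU (5 mol%), CH2Cl2, rt
Reagents that add atoms: none
Why: Base-catalysed oxa-Michael addition of the alcohol to the doubly activated vinylphosphonate gives the β-alkoxy phosphonoacetate.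

Step 12
Reactants: 20 methyl 2-(dimethoxyphosphoryl)-3-[(4-methoxybenzyl)oxy]propanoate
Product: 21 2-(dimethoxyphosphoryl)-3-[(4-methoxybenzyl)oxy]propanoic acid
Conditions: LiOH·H2O (1.05 equiv), THF/H2O, 0 °C; then 1 M HCl to pH 3
Reagents that add atoms: lithium hydroxide, [Li+].[OH-]
Why: Saponification with one equivalent of hydroxide at 0 °C should cleave the carboxylic methyl ester faster than the phosphonate esters and give the acid on acidification.

Step 13
Reactants: 17 C6 alcohol (α-hydroxy ketone); 21 2-(dimethoxyphosphoryl)-3-[(4-methoxybenzyl)oxy]propanoic acid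
Product: 22 C6 phosphonoacetate ester
Conditions: DCC, DMAP (10 mol%), CH2Cl2, 0 °C
Reagents that add atoms: none
Why: Steglich esterification acylates the only free hydroxyl (C6), and the phosphonate-bearing carbon is a stereocentre of no consequence because both epimers converge in step 14.

Step 14
Reactants: 22 C6 phosphonoacetate ester
Product: 23 butenolide with C8 OTBS and C13 OPMB
Conditions: LiCl, iPr2NEt, MeCN (5 mM), 0 °C → rt
Reagents that add atoms: none
Why: Intramolecular Horner–Wadsworth–Emmons olefination with LiCl and an amine base should close the five-membered ring onto the activated C7 ketone faster than the phosphonate anion can lose its β-alkoxide or the ketone can enolise, forming the C7=C11 butenolide.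

Step 15
Reactants: 23 butenolide with C8 OTBS and C13 OPMB
Product: 24 C8 alcohol
Conditions: HF·pyridine, THF, 0 °C → rt
Reagents that add atoms: none
Why: Fluoride-mediated desilylation of the remaining TBS ether frees the C8 hydroxyl under non-basic conditions that should not deprotonate the γ-positions of the butenolide.

Step 16
Reactants: 24 C8 alcohol; 25 tigloyl chloride
Product: 26 C8 tiglate
Conditions: 25, Et3N, DMAP (cat.), CH2Cl2, 0 °C
Reagents that add atoms: none
Why: DMAP-catalysed O-acylation with the acid chloride at 0 °C installs the (E)-2-methylbut-2-enoate on the hindered secondary alcohol without breaking the C8–O bond, so the C8 configuration is kept.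

Step 17
Reactants: 26 C8 tiglate
Product: 27 C13 alcohol
Conditions: DDQ, CH2Cl2/pH 7 phosphate buffer (10:1), 0 °C → rt
Reagents that add atoms: none
Why: Oxidative cleavage of the 4-methoxybenzyl ether by DDQ (hydride abstraction at the electron-rich benzylic carbon, then hydrolysis) at buffered pH should leave esters, enone, epoxide and alkenes untouched.

Step 18
Reactants: 27 C13 alcohol
Product: 28 C13 acetate with C1 isopropenyl ketone
Conditions: Ac2O, pyridine, DMAP (cat.), CH2Cl2, 0 °C
Reagents that add atoms: acetic anhydride, CC(=O)OC(C)=O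
Why: DMAP-catalysed acetylation of the only free hydroxyl, a primary allylic alcohol, completes the C13 acetate.

Step 19
Reactants: 28 C13 acetate with C1 isopropenyl ketone
Product: 29 open-chain diene with free C1 hydroxyl (metathesis precursor)
Conditions: (R)-2-methyl-CBS-oxazaborolidine (1 equiv), catecholborane (2 equiv), toluene, −78 °C; aqueous NaHCO3 work-up
Reagents that add atoms: none
Why: Corey–Bakshi–Shibata reduction, in which the ketone binds the (R)-oxazaborolidine with the isopropenyl group as the large substituent so that hydride from catecholborane should give the 1S alcohol, while the lactone and the esters are not reduced at −78 °C.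

Step 20
Reactants: 29 open-chain diene with free C1 hydroxyl (metathesis precursor)
Product: 30 (9Z)-9,10-didehydro target
Conditions: second-generation Hoveyda–Grubbs catalyst RuCl2(H2IMes)(=CH-C6H4-2-OiPr) (15 mol%, in portions), 1,4-benzoquinone (20 mol%), toluene (1 mM), 80 °C, argon sparge
Reagents that add atoms: none
Why: Ring-closing olefin metathesis by [2+2] cycloaddition and cycloreversion through ruthenacyclobutanes: the catalyst loads on the monosubstituted C8 vinyl group, the resulting C9 alkylidene adds across the 1,1-disubstituted isopropenyl alkene, and ethylene is released and swept out so that closure is not reversed. The closest known reaction type is ring-closing metathesis to ten-membered carbocycles that contain a trisubstituted alkene. The ten-membered ring closes end to end by attack of the C9 ruthenium carbene on the C10=CH2 bond, helped by the cis-epoxide and the flat butenolide, which turn the C1–C4 chain back toward C8, and by the free allylic C1 hydroxyl, which speeds metathesis of the neighbouring alkene. No stereocentre is formed; the alkene geometry is expected to be ring-cis (9Z) because that is the less strained cyclodecene, and it is to be checked before hydrogenation. The step needs site selectivity among four alkenes and ring closure over dimerisation: the tetrasubstituted butenolide alkene and the conjugated trisubstituted tiglate alkene are inert to the catalyst, only the vinyl group initiates, and high dilution with portionwise catalyst favours the intramolecular path.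

Step 21
Reactants: 30 (9Z)-9,10-didehydro target
Product: 31 CNP0159184.1 (target)
Conditions: [Ir(cod)(PCy3)(py)]PF6 (10 mol%), H2 (1 atm), CH2Cl2, 0 °C → rt
Reagents that add atoms: none
Why: Hydroxyl-directed hydrogenation, in which the cationic iridium catalyst binds the C1 hydroxyl and the neighbouring alkene while A(1,3) strain with C8 holds the C1–H bond in the alkene plane, should deliver both hydrogens to the face on the hydroxyl side and give the 1,10-anti (10R) product, with the conjugated tiglate and the tetrasubstituted butenolide alkenes reacting much more slowly.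

**Compound list**
1 | nerol, (2Z)-3,7-dimethylocta-2,6-dien-1-ol | CC(C)=CCC/C(C)=C\CO | starting material
2 | (2S,3R)-2,3-epoxynerol, [(2S,3R)-3-methyl-3-(4-methylpent-3-en-1-yl)oxiran-2-yl]methanol | CC(C)=CCC[C@@]1(C)O[C@H]1CO | intermediate
3 | (2R,3R)-3-methyl-3-(4-methylpent-3-en-1-yl)oxirane-2-carbaldehyde | CC(C)=CCC[C@@]1(C)O[C@H]1C=O | intermediate
4 | 1,3-dithiane | C1CSCSC1 | starting material
5 | 2-lithio-1,3-dithiane | [Li]C1SCCCS1 | intermediate
6 | lithium (R)-(1,3-dithian-2-yl)[(2S,3R)-3-methyl-3-(4-methylpent-3-en-1-yl)oxiran-2-yl]methanolate | CC(C)=CCC[C@@]1(C)O[C@H]1[C@@H](O[Li])C1SCCCS1 | intermediate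
7 | triethyl{(R)-(1,3-dithian-2-yl)[(2S,3R)-3-methyl-3-(4-methylpent-3-en-1-yl)oxiran-2-yl]methoxy}silane | CC(C)=CCC[C@@]1(C)O[C@H]1[C@@H](O[Si](CC)(CC)CC)C1SCCCS1 | intermediate
8 | (2R)-2-[(2S,3R)-3-methyl-3-(4-methylpent-3-en-1-yl)oxiran-2-yl]-2-(triethylsilyloxy)acetaldehyde | CC(C)=CCC[C@@]1(C)O[C@H]1[C@@H](O[Si](CC)(CC)CC)C=O | intermediate
9 | 2-[(1E)-3-(tert-butyldimethylsilyloxy)prop-1-en-1-yl]-4,4,5,5-tetramethyl-1,3,2-dioxaborolane | CC(C)(C)[Si](C)(C)OC/C=C/B1OC(C)(C)C(C)(C)O1 | starting material
10 | 2-[(2E)-3-(tert-butyldimethylsilyloxy)prop-2-en-1-yl]-4,4,5,5-tetramethyl-1,3,2-dioxaborolane | CC(C)(C)[Si](C)(C)O/C=C/CB1OC(C)(C)C(C)(C)O1 | intermediate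
11 | (3S,4S,5S)-3-(tert-butyldimethylsilyloxy)-5-[(2S,3R)-3-methyl-3-(4-methylpent-3-en-1-yl)oxiran-2-yl]-5-(triethylsilyloxy)pent-1-en-4-ol (C6 S, C7 S, C8 S) | CC(C)=CCC[C@@]1(C)O[C@H]1[C@@H](O[Si](CC)(CC)CC)[C@@H](O)[C@@H](O[Si](C)(C)C(C)(C)C)C=C | intermediate
12 | ozonide of 11 (5,5-dimethyl-1,2,4-trioxolan-3-yl group in place of Me2C=CH) | CC1(C)OOC(CC[C@@]2(C)O[C@H]2[C@@H](O[Si](CC)(CC)CC)[C@@H](O)[C@@H](O[Si](C)(C)C(C)(C)C)C=C)O1 | intermediate
13 | C1 aldehyde (CHO in place of Me2C=CH of 11; 4R,5S,6S,7S,8S) | O=CCC[C@@]1(C)O[C@H]1[C@@H](O[Si](CC)(CC)CC)[C@@H](O)[C@@H](O[Si](C)(C)C(C)(C)C)C=C | intermediate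
14 | isopropenylmagnesium bromide | CC(=C)[Mg]Br | starting material
15 | C1,C7-diol with C1 isopropenyl carbinol, both C1 epimers (4R,5S,6S,7S,8S) | CC(=C)C(O)CC[C@@]1(C)O[C@H]1[C@@H](O[Si](CC)(CC)CC)[C@@H](O)[C@@H](O[Si](C)(C)C(C)(C)C)C=C | intermediate
16 | C1,C7-diketone with C6 OTES and C8 OTBS (4R,5S,6R,8S) | CC(=C)C(=O)CC[C@@]1(C)O[C@H]1[C@@H](O[Si](CC)(CC)CC)C(=O)[C@@H](O[Si](C)(C)C(C)(C)C)C=C | intermediate
17 | C6 alcohol of the diketone (4R,5S,6R,8S) | CC(=C)C(=O)CC[C@@]1(C)O[C@H]1[C@@H](O)C(=O)[C@@H](O[Si](C)(C)C(C)(C)C)C=C | intermediate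
18 | 4-methoxybenzyl alcohol | COc1ccc(CO)cc1 | starting material
19 | methyl 2-(dimethoxyphosphoryl)acrylate | C=C(C(=O)OC)P(=O)(OC)OC | starting material
20 | methyl 2-(dimethoxyphosphoryl)-3-[(4-methoxybenzyl)oxy]propanoate (racemic) | COC(=O)C(COCc1ccc(OC)cc1)P(=O)(OC)OC | intermediate
21 | 2-(dimethoxyphosphoryl)-3-[(4-methoxybenzyl)oxy]propanoic acid (racemic) | OC(=O)C(COCc1ccc(OC)cc1)P(=O)(OC)OC | intermediate
22 | C6 ester of 17 with acid 21 (4R,5S,6R,8S; phosphonate carbon both epimers) | CC(=C)C(=O)CC[C@@]1(C)O[C@H]1[C@@H](OC(=O)C(COCc1ccc(OC)cc1)P(=O)(OC)OC)C(=O)[C@@H](O[Si](C)(C)C(C)(C)C)C=C | intermediate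
23 | butenolide with C8 OTBS, C13 OPMB and C1 isopropenyl ketone (4R,5S,6S,8S) | CC(=C)C(=O)CC[C@@]1(C)O[C@H]1[C@H]1OC(=O)C(COCc2ccc(OC)cc2)=C1[C@@H](O[Si](C)(C)C(C)(C)C)C=C | intermediate
24 | butenolide with free C8 hydroxyl, C13 OPMB (4R,5S,6S,8S) | CC(=C)C(=O)CC[C@@]1(C)O[C@H]1[C@H]1OC(=O)C(COCc2ccc(OC)cc2)=C1[C@@H](O)C=C | intermediate
25 | tigloyl chloride, (E)-2-methylbut-2-enoyl chloride | C/C=C(\C)C(Cl)=O | starting material
26 | C8 tiglate, C13 OPMB (4R,5S,6S,8S) | CC(=C)C(=O)CC[C@@]1(C)O[C@H]1[C@H]1OC(=O)C(COCc2ccc(OC)cc2)=C1[C@@H](OC(=O)/C(C)=C/C)C=C | intermediate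
27 | C8 tiglate, free C13 hydroxyl (4R,5S,6S,8S) | CC(=C)C(=O)CC[C@@]1(C)O[C@H]1[C@H]1OC(=O)C(CO)=C1[C@@H](OC(=O)/C(C)=C/C)C=C | intermediate
28 | C8 tiglate, C13 acetate, C1 isopropenyl ketone (4R,5S,6S,8S) | CC(=C)C(=O)CC[C@@]1(C)O[C@H]1[C@H]1OC(=O)C(COC(C)=O)=C1[C@@H](OC(=O)/C(C)=C/C)C=C | intermediate
29 | open-chain diene with epoxide, butenolide, C8 tiglate, C13 acetate and free C1 hydroxyl (1S,4R,5S,6S,8S) | C/C=C(\C)C(=O)O[C@@H](C=C)C1=C(COC(C)=O)C(=O)O[C@@H]1[C@@H]1O[C@]1(C)CC[C@H](O)C(C)=C | intermediate
30 | (9Z)-9,10-didehydro target (1S,4R,5S,6S,8S) | C/C=C(\C)C(=O)O[C@H]1/C=C(/C)[C@@H](O)CC[C@@]2(C)O[C@H]2[C@H]2OC(=O)C(COC(C)=O)=C12 | intermediate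
31 | CNP0159184.1 (1S,4R,5S,6S,8S,10R) | C/C=C(\C)C(=O)O[C@H]1C[C@@H](C)[C@@H](O)CC[C@@]2(C)O[C@H]2[C@H]2OC(=O)C(COC(C)=O)=C12 | target

**Step count and risks**
Total steps: 21 (steps 5, 11 and 12 make the two reagents). Longest linear sequence: 18 (steps 1–4, 6–10, 13–21).

Step 20 (ring closure). The C9 ruthenium carbene may dimerise or oligomerise faster than it closes the strained ten-membered ring. At 80 °C the free C1 hydroxyl may also open the C4–C5 epoxide, or a ruthenium hydride may move the C8 vinyl group into conjugation. The fallback closes the ring one step earlier, with C1 still a ketone and no free hydroxyl. It sets out from 28: the same catalyst and dilution should give the macrocyclic enone F1. Reduction of F1 with (R)-2-methyl-CBS-oxazaborolidine and catecholborane at −78 °C, the ring alkenyl group acting as the large substituent, comes back to the route at 30.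

Step 21 (hydrogenation). Hydrogen may be delivered to the wrong face of C10 if the ring, and not A(1,3) strain, decides which C1 substituent lies in the alkene plane; the result would be the 1,10-syn product. Slow reduction of the tiglate alkene is a second concern. The fallback makes C10 in the C1-epimeric series and corrects C1 afterwards. It sets out from 28: reduction with (S)-2-methyl-CBS-oxazaborolidine gives the 1R diene F2, ring-closing metathesis as in step 20 gives the 1R cyclodecene F3, and the same directed hydrogenation, now working from the other ring face, should give the (1R,10R) alcohol F4. Mitsunobu inversion with chloroacetic acid, PPh3 and diisopropyl azodicarboxylate gives the 1S chloroacetate F5. Thiourea with NaHCO3 in ethanol removes the chloroacetate selectively beside the acetate and the tiglate, and the sequence comes back at 31.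

Step 6 (allylboration). Facial selectivity may be poor if the catalyst's preference for the si face opposes the intrinsic bias of the α-silyloxy aldehyde, and the reaction may be slow with this hindered aldehyde. Because C7 is oxidised later, the 8S centre can equally be made by re-face attack of the Z reagent. The fallback sets out from 8: allyl tert-butyldimethylsilyl ether, s-BuLi (THF, −78 °C) and 2-isopropoxy-4,4,5,5-tetramethyl-1,3,2-dioxaborolane give the Z γ-silyloxyallylboronate F6. With (R)-TRIP this should add to the re face and give the 7,8-syn (7R,8S) adduct F7. Ozonolysis as in step 7 goes through the ozonide F8 to the C1 aldehyde F9, isopropenylmagnesium bromide gives the diol F10, and Dess–Martin oxidation as in step 9 comes back to the route at 16.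

**Further compounds**
F1 | step 20 | macrocyclic (9Z)-9-en-1-one, the C1 ketone of 30 | C/C=C(\C)C(=O)O[C@H]1/C=C(/C)C(=O)CC[C@@]2(C)O[C@H]2[C@H]2OC(=O)C(COC(C)=O)=C12
F2 | step 21 | 1R epimer of 29 | C/C=C(\C)C(=O)O[C@@H](C=C)C1=C(COC(C)=O)C(=O)O[C@@H]1[C@@H]1O[C@]1(C)CC[C@@H](O)C(C)=C
F3 | step 21 | 1R epimer of 30 | C/C=C(\C)C(=O)O[C@H]1/C=C(/C)[C@H](O)CC[C@@]2(C)O[C@H]2[C@H]2OC(=O)C(COC(C)=O)=C12
F4 | step 21 | (1R,10R) alcohol, the 1-epimer of 31 | C/C=C(\C)C(=O)O[C@H]1C[C@@H](C)[C@H](O)CC[C@@]2(C)O[C@H]2[C@H]2OC(=O)C(COC(C)=O)=C12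
F5 | step 21 | (1S)-chloroacetate of 31 | C/C=C(\C)C(=O)O[C@H]1C[C@@H](C)[C@@H](OC(=O)CCl)CC[C@@]2(C)O[C@H]2[C@H]2OC(=O)C(COC(C)=O)=C12
F6 | step 6 | 2-[(2Z)-3-(tert-butyldimethylsilyloxy)prop-2-en-1-yl]-4,4,5,5-tetramethyl-1,3,2-dioxaborolane | CC(C)(C)[Si](C)(C)O/C=C\CB1OC(C)(C)C(C)(C)O1
F7 | step 6 | 7,8-syn adduct, the (7R) epimer of 11 | CC(C)=CCC[C@@]1(C)O[C@H]1[C@@H](O[Si](CC)(CC)CC)[C@H](O)[C@@H](O[Si](C)(C)C(C)(C)C)C=C
F8 | step 6 | ozonide of F7 | CC1(C)OOC(CC[C@@]2(C)O[C@H]2[C@@H](O[Si](CC)(CC)CC)[C@H](O)[C@@H](O[Si](C)(C)C(C)(C)C)C=C)O1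
F9 | step 6 | C1 aldehyde, the (7R) epimer of 13 | O=CCC[C@@]1(C)O[C@H]1[C@@H](O[Si](CC)(CC)CC)[C@H](O)[C@@H](O[Si](C)(C)C(C)(C)C)C=C
F10 | step 6 | C1,C7-diol, the (7R) epimer of 15 (both C1 epimers) | CC(=C)C(O)CC[C@@]1(C)O[C@H]1[C@@H](O[Si](CC)(CC)CC)[C@H](O)[C@@H](O[Si](C)(C)C(C)(C)C)C=C
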